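Retrosynthesis: both aryl–CH bonds at the bridging 3-methylbutylidene carbon are cut first (two identical 3-prenylphloroacetophenone rings + isovaleraldehyde). Each C3–prenyl bond is then traced back to a 1,1-dimethylallyl ether on O4, and the O4–C bond to phloroacetophenone + a C5 propargylic chloride.
Forward: both benzene rings are bought. The O4–C5 ether is made (step 1) and the alkyne half-reduced (step 2). In one flask a [3,3] shift then forms C3–prenyl, and an amine-mediated ortho-quinone-methide dimerization, the presumed biosynthetic union, forms C5–CH–C5' (step 3).
Enabling feature (acetophenone numbering: C1 acetyl carbon, O2/O4/O6 hydroxyl oxygens): O4 lies between C3 and C5, the two equivalent unsubstituted ring carbons, and hands the prenyl group to C3 sigmatropically. C5, flanked by O4–H and O6–H, is then first a nucleophile and, as the exocyclic carbon of an o-quinone methide, an electrophile. Because the bridging CH carries two identical rings, one monomer plays both roles.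
Stereochemistry: none to set. The bridging CH bears two constitutionally identical aryl groups, so the target is achiral; "single enantiomer" is taken to mean this one achiral compound.

Key step: step 3

Step 1
Reactants: 1 1-(2,4,6-trihydroxyphenyl)ethan-1-one (phloroacetophenone, dried); 2 3-chloro-3-methylbut-1-yne
Product: 3 1-[2,6-dihydroxy-4-(2-methylbut-3-yn-2-yloxy)phenyl]ethan-1-one
Conditions: 2 (1.05 equiv), CuCl2·2H2O (1 mol %), DBU (1.1 equiv), MeCN, 0 °C
Reagents that add atoms: none
Why: Copper-catalysed propargylic etherification of a phenol (phenoxide attack at the tertiary carbon of a copper acetylide/allenylidene): O4–H, para to the acetyl group and not hydrogen-bonded to it, is the most acidic hydroxyl, so one equivalent of base and of 2 should alkylate O4 once, and the resulting ether is a weaker acid and more hindered than 1, which brakes a second alkylation.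

Step 2
Reactants: 3 1-[2,6-dihydroxy-4-(2-methylbut-3-yn-2-yloxy)phenyl]ethan-1-one
Product: 4 1-[2,6-dihydroxy-4-(2-methylbut-3-en-2-yloxy)phenyl]ethan-1-one
Conditions: H2 (1 atm), Lindlar catalyst, quinoline, EtOAc, 20 °C, stopped after 1 equiv H2; filtered, concentrated below 30 °C
Reagents that add atoms: none
Why: Lindlar semihydrogenation: the lead- and quinoline-poisoned palladium should add one equivalent of H2 to the terminal alkyne and leave the aryl ketone, the phenols and the tertiary allylic C–O bond untouched at room temperature.

Step 3
Reactants: 4 1-[2,6-dihydroxy-4-(2-methylbut-3-en-2-yloxy)phenyl]ethan-1-one (2 equiv); 5 3-methylbutanal (isovaleraldehyde, 1 equiv)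
Product: 9 1,1-bis[3-acetyl-2,4,6-trihydroxy-5-(3-methylbut-2-en-1-yl)phenyl]-3-methylbutane (target CNP0215781.0), via 3-prenylphloroacetophenone 6 (not isolated), via Mannich base 7 (not isolated), via ortho-quinone methide 8 (not isolated)
Conditions: PhMe, 110 °C, Ar; then 5 (0.5 equiv based on 4), pyrrolidine (20 mol %), THF, 45 °C; aq. NH4Cl work-up
Reagents that add atoms: none
Why: On heating, the O4–C(CH3)2–CH=CH2 unit of 4 undergoes an aromatic Claisen ([3,3]) shift through a six-membered transition state that bonds its CH2 terminus to C3 (C3 and C5 are equivalent and both ortho to O4), and enolization gives the linear prenyl ketone 6; pyrrolidine and 5 then form an iminium ion that the one remaining ring carbon C5 attacks (Mannich/Betti reaction, 7), pyrrolidine is expelled from the phenoxide to give ortho-quinone methide 8, and C5 of a second molecule of 6 adds to the exocyclic carbon of 8 and re-aromatizes to 9, which frees the amine for the next turnover. The closest known reaction types are the Claisen rearrangement of aryl 1,1-dimethylallyl ethers to ortho-prenylphenols and the pseudo-three-component condensation of two acylphloroglucinols with an aliphatic aldehyde through an ortho-quinone methide. No ring is closed (four C–C bonds are made on two bought rings) and no stereocentre is formed, because the bridging carbon ends with two identical aryl groups. The step needs linear rather than reverse prenyl and exactly one prenyl per ring, both fixed by the single ether group and the single [3,3] shift into a free ortho carbon. It also needs C-arylation of 8 rather than cycloaddition to a prenyl double bond, hydrogen shift to a hydroxystyrene or oligomerization; this is secured because after the shift every ring has exactly one unsubstituted, strongly nucleophilic carbon, 5 is the limiting component, and the medium stays acid-free so the ortho-prenylphenols cannot cyclize to chromans.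

Compound list
1 | 1-(2,4,6-trihydroxyphenyl)ethan-1-one (phloroacetophenone) | CC(=O)c1c(O)cc(O)cc1O | starting material
2 | 3-chloro-3-methylbut-1-yne | CC(C)(Cl)C#C | starting material
3 | 1-[2,6-dihydroxy-4-(2-methylbut-3-yn-2-yloxy)phenyl]ethan-1-one | CC(=O)c1c(O)cc(OC(C)(C)C#C)cc1O | intermediate
4 | 1-[2,6-dihydroxy-4-(2-methylbut-3-en-2-yloxy)phenyl]ethan-1-one | CC(=O)c1c(O)cc(OC(C)(C)C=C)cc1O | intermediate
5 | 3-methylbutanal (isovaleraldehyde) | CC(C)CC=O | starting material
6 | 1-[2,4,6-trihydroxy-3-(3-methylbut-2-en-1-yl)phenyl]ethan-1-one (3-prenylphloroacetophenone) | CC(=O)c1c(O)cc(O)c(CC=C(C)C)c1O | intermediate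
7 | 1-[2,4,6-trihydroxy-3-(3-methylbut-2-en-1-yl)-5-(3-methyl-1-pyrrolidin-1-ylbutyl)phenyl]ethan-1-one (Mannich base, racemic) | CC(=O)c1c(O)c(CC=C(C)C)c(O)c(C(CC(C)C)N2CCCC2)c1O | intermediate
8 | 4-acetyl-3,5-dihydroxy-6-(3-methylbutylidene)-2-(3-methylbut-2-en-1-yl)cyclohexa-2,4-dien-1-one (ortho-quinone methide, one tautomer, exocyclic C=C geometry not defined) | CC(=O)C1=C(O)C(=CCC(C)C)C(=O)C(CC=C(C)C)=C1O | intermediate
9 | 1,1-bis[3-acetyl-2,4,6-trihydroxy-5-(3-methylbut-2-en-1-yl)phenyl]-3-methylbutane (CNP0215781.0, achiral) | CC(=O)c1c(O)c(CC=C(C)C)c(O)c(C(CC(C)C)c2c(O)c(CC=C(C)C)c(O)c(C(C)=O)c2O)c1O | target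

Total step count: 3. Longest linear sequence: 3 steps (1 → 3 → 4 → 9).

Steps most likely to fail

Step 1. The ambident phenoxide of 1 may be alkylated on carbon or on two oxygens instead of once on O4, or the chelating hydroxy ketone may bind the copper so that the propargylic substitution stalls. The fallback replaces O-alkylation/[3,3] shift by direct C-alkylation. It sets out from 1, which is treated with 3-methylbut-2-enyl bromide (1.0 equiv) and DBU in THF at room temperature (alternatively 10% aqueous KOH, 0 °C). The 3,5-diprenyl and O-prenyl by-products expected from this statistical alkylation are removed by chromatography. The fallback comes back to the route at 6, now isolated, which is taken through the second stage of step 3 (5, pyrrolidine, THF, 45 °C). No new compound arises on this way.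

Step 3. The tertiary allyl ether may ionize and lose its C5 unit instead of rearranging, and the ortho-quinone methide may be drained by hydrogen shift to a 2-hydroxystyrene or by cycloaddition to prenyl double bonds before the second ring adds. The fallback builds the bridge while no prenyl group and no tertiary ether is present. It sets out from 1 and 5: condensation of 1 (4 equiv, excess to suppress oligomers) with 5 under pyrrolidine catalysis (THF, 45 °C) should give 1,1-bis(3-acetyl-2,4,6-trihydroxyphenyl)-3-methylbutane F1, in which each ring keeps exactly one unsubstituted carbon. Twofold C-prenylation of F1 with 3-methylbut-2-enyl bromide (2.2 equiv) in 10% aqueous KOH at 0 °C can then take place on carbon only at those two positions, and the fallback comes back to the route at 9.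

Step 2. The terminal alkene may be over-reduced, and the labile tertiary allyl ether may be lost by ionization or premature rearrangement on the catalyst or during concentration. The fallback avoids both the alkyne and the tertiary ether and sets out from 1. O4-allylation (allyl bromide 1.0 equiv, K2CO3, acetone, 20 °C) should give 1-[2,6-dihydroxy-4-(prop-2-en-1-yloxy)phenyl]ethan-1-one F2. Aromatic Claisen rearrangement (N,N-diethylaniline, 190 °C) should give 1-[2,4,6-trihydroxy-3-(prop-2-en-1-yl)phenyl]ethan-1-one F3. Olefin cross-metathesis of F3 with 2-methylbut-2-ene (excess, second-generation Ru–NHC benzylidene catalyst 5 mol %, CH2Cl2, 40 °C) turns the allyl into the prenyl group, and the fallback comes back to the route at 6, which then enters the second stage of step 3.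

Further compounds
F0 | step 1 | none | none
F1 | step 3 | 1,1-bis(3-acetyl-2,4,6-trihydroxyphenyl)-3-methylbutane | CC(=O)c1c(O)cc(O)c(C(CC(C)C)c2c(O)cc(O)c(C(C)=O)c2O)c1O
F2 | step 2 | 1-[2,6-dihydroxy-4-(prop-2-en-1-yloxy)phenyl]ethan-1-one | CC(=O)c1c(O)cc(OCC=C)cc1O
F3 | step 2 | 1-[2,4,6-trihydroxy-3-(prop-2-en-1-yl)phenyl]ethan-1-one | CC(=O)c1c(O)cc(O)c(CC=C)c1O
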